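# Proposed synthesis of (3S)-3-(3-hydroxy-2,4,5-trimethoxyphenyl)-8-methoxychroman-7-ol (24)

Position labels O1, C2, C3, C4, C4a, C5–C8, C8a (chroman part) and C1'–C6' (ring B) are those of the target. They are used for the corresponding atoms of every intermediate.

## Analysis of the target

Target 24 is an isoflavan: a benzene ring A fused to a dihydropyran, with a pentasubstituted aryl ring B on C3. C3 is the only stereocentre and is (S). It is a tertiary benzylic carbon between two methylene groups (C2 on O1, C4 on ring A) and is not acidic. Once set it is endangered only if C2 or C4 becomes a carbonyl or cationic carbon, or if a C3=C4 double bond is formed. Ring A carries three adjacent oxygens: O1 on C8a, a methoxy group on C8 and a free hydroxyl on C7. Ring B carries four adjacent oxygens on C2'–C5', with the free hydroxyl at the inner position C3'. Both phenols sit on very electron-rich rings and are prone to oxidation, so they should be masked or released late. The difficulty is to place seven oxygen substituents without regiochemical doubt and to set an isolated stereocentre that has no neighbouring functional group to direct it. The strategy rests on the oxygens at C8a and C7 being 1,3 to each other with the C8 methoxy carbon between them and the side-chain carbon C4a next to C8a. That is the pattern of a 4-alkyl-2-methoxycyclohexane-1,3-dione such as 20, which a Claisen cyclization of a δ-keto ester with a methoxyacetyl ketone delivers.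

## Retrosynthetic reasoning

The free C3' hydroxyl of 24 is traced back to the benzyl ether 23. Benzyl is chosen because it tolerates organolithium, hydride, alkoxide and chloride reagents and is removed last by hydrogenolysis. No other benzylic C–O bond is present in 23.

The O1–C2 bond of 23 is cut next, giving the triol 22, whose silyl ether is 21. A Mitsunobu etherification closes this bond at a primary carbon, so C3 is not touched. Of the two phenols of 22 only the one on C8a can reach C2 through a six-membered ring, so no phenol protection on ring A is needed.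

The 2-methoxyresorcinol ring of 21 is taken back by one formal addition of H2 to the cyclohexane-1,3-dione 20. The forward step is a single ketone α,β-dehydrogenation followed by tautomerization. This changes an aromatic ring that would have to be bought with three differentiated oxygens into a carbocycle that can be made from a chain.

In 20 the C7–C8 bond is cut, which opens ring A to the δ-keto ester 19. This is the central disconnection. The C8 carbon of 19 lies between the ketone and the methoxy group and is the only enolizable position from which the ester can be reached through a six-membered ring. The three oxygens of ring A and the position of the side chain are therefore written into the chain and cannot be scrambled. The forward step is an alkoxide-mediated Claisen cyclization driven by the acidity of the dione.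

Keto ester 19 is simplified by adding back a methoxycarbonyl group on C4a, giving 18. That β-keto ester is cut at C4a–C5 into the Michael acceptor methyl acrylate 17 and the monoalkylated keto ester 16. Compound 16 is cut at C4–C4a into the iodide 14 and methyl 4-methoxyacetoacetate 15. The ester of 15 makes C4a the only nucleophilic carbon in both C–C bond formations and is removed afterwards by chloride-mediated dealkoxycarbonylation. A triisopropylsilyl ether is used on the C2 oxygen instead of a smaller silyl group for two reasons. It should resist chloride at high temperature. It also should not migrate to the neighbouring hydroxyl in the mono-protected diol 13, which would racemize C3.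

Iodide 14 comes from alcohol 13, and 13 from acetate 12 and monoacetate 11 by exchange of the two oxygen functions. Compound 11 is the product of lipase desymmetrization of the prochiral diol 10. C3 is set here catalytically on a small molecule whose enantiomeric purity can be checked before the chain is built.

Diol 10 is the reduction product of the arylmalonate 9, which is cut at the aryl–C3 bond into the aryl bromide 7 and diethyl malonate 8. A palladium-catalysed malonate arylation brings in C2, C3 and C4 in one step and gives the symmetric substrate needed for the enzyme.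

Ring B is built from 2,6-dimethoxyphenol 1, whose free hydroxyl is already at the inner position that becomes C3'. After benzylation to 2, double bromination gives the symmetric dibromide 3. In 3 the two bromines mark C1' and C5' and are equivalent, so a single bromine–lithium exchange, borylation and oxidation to phenol 6, and methylation to 7 settle the substitution pattern by symmetry and not by a selectivity that would have to be won.

## Alternatives that were turned down

Alternative 1: The C3–C1' bond is cut, together with a temporary bond between C4 and the oxygen on C2'. In the forward direction the quinone A2 is activated by a chiral TADDOL complex of tetravalent titanium, prepared from TiCl4 and Ti(OiPr)4. It is attacked by C3 of the 2H-chromene A3, and the quinone oxygen then closes on C4 to give the cis-fused pterocarpan A1. Hydrogenolysis of the benzylic C4–O bond would then open A1 to the isoflavan. This route is much more convergent than the chosen one: ring A is bought as an arene and C3 is set in the same step that joins the two halves. Against it, the quinone delivers oxygen only at C2', C4' and C5' of ring B. The C3' hydroxyl, which lies between two oxygen-bearing carbons, is missing and would have to be introduced late, or carried in a more substituted quinone whose two enone halves would no longer be clearly differentiated. After ring opening, the C2' and C5' hydroxyls would also need methylation while C7 and C3' stay distinct, and the chiral titanium reagent is stoichiometric. Alternative 1 is stronger on step count to the carbon skeleton. The chosen strategy offers in its place an unambiguous position for every one of the seven oxygens.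

Alternative 2: The O1–C8a bond and the C8–O bond are cut. In the forward direction LiN(iPr)2 removes the C8 hydrogen of the bromoarene A5, loss of LiBr gives the C8–C8a aryne, the tethered C2 alkoxide adds to C8a, and the C8 aryllithium is trapped with B(OMe)3 and oxidized with H2O2 to the chromanol A4. In its favour, both rings are purchased as arenes, the pyran ring and the C8 oxygen arrive in one flask, and the same enzymatic desymmetrization could set C3, so the route would be shorter. Against it, the C8 aryllithium is generated next to the secondary amine set free from the base. If it is protonated before borylation, the oxygen at C8 is lost for good. Amide addition to the aryne also competes with ring closure, and methylation at C8 and removal of two acetal groups still follow. Alternative 2 is stronger on step economy. The chosen strategy has the C8 oxygen in the chain from the start and lets ring size, not the lifetime of an anion, decide the regiochemistry.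

Alternative 3: The C3–C4 and O1–C2 bonds are cut in a hetero-Diels–Alder sense. In the forward direction t-BuMgCl converts the O-Boc salicyl alcohol A7 into an ortho-quinone methide, which adds to the Z enol ether A8 bearing a (1R,2S)-2-phenylcyclohexyl auxiliary. The product is the 2,3-cis acetal A6, with C3 set by the auxiliary. Reductive removal of the C2 alkoxy group and hydrogenolysis of both benzyl ethers would finish the synthesis. This is the most convergent of the four plans and is clearly stronger on step count. Against it, C3 is created next to an acetal carbon that must later be ionized. The C2 oxocarbenium ion can lose the C3 proton to give a 4H-chromene enol ether, which erases the stereocentre. The Z enol ether of a hindered, tetra-oxygenated arylacetaldehyde must also be geometrically pure, and the auxiliary is stoichiometric. The chosen strategy offers in its place a C3 centre that is never adjacent to a cationic or carbonyl carbon after it is set, and absolute configuration from a catalytic enzyme.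

Key step: step 14

Assumption: the lipase is taken to acetylate the enantiotopic hydroxymethyl group that leads to the (S)-monoacetate 11. If it prefers the other arm, 11 is reached by enzymatic hydrolysis of the diacetate (fallback to step 7) and nothing else changes.

Remark: enolates, alkoxides and phenoxides that are only protonated on work-up are treated as the same compound as their acid form and carry no separate number.

## Route

Step 1
Reactants: 1 2,6-dimethoxyphenol
Product: 2 2-(benzyloxy)-1,3-dimethoxybenzene
Conditions: BnBr, K2CO3, DMF, 60 °C
Reagents that add atoms: benzyl bromide, BrCc1ccccc1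
Why: Williamson ether synthesis on the only nucleophilic site; the benzyl ether marks the oxygen that becomes the free C3' hydroxyl and survives every later step up to hydrogenolysis.

Step 2
Reactants: 2 2-(benzyloxy)-1,3-dimethoxybenzene
Product: 3 3-(benzyloxy)-1,5-dibromo-2,4-dimethoxybenzene
Conditions: NBS (2.1 equiv), MeCN, 0 °C to rt
Reagents that add atoms: N-bromosuccinimide, O=C1CCC(=O)N1Br
Why: Electrophilic aromatic bromination; each bromine should enter ortho to one in-plane methoxy group and para to the other, while the position para to the twisted central benzyloxy group is the least activated, so the symmetric dibromide is expected.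

Step 3
Reactants: 3 3-(benzyloxy)-1,5-dibromo-2,4-dimethoxybenzene
Product: 6 3-(benzyloxy)-5-bromo-2,4-dimethoxyphenol, via aryllithium 4 (not isolated), via dimethyl arylboronate 5 (not isolated)
Conditions: n-BuLi (1.0 equiv), THF, −78 °C; B(OMe)3, −78 °C to rt; then 30% H2O2, AcOH, 0 °C to rt
Reagents that add atoms: n-butyllithium, [Li]CCCC (lithium of 4); trimethyl borate, COB(OC)OC (boron and methoxy groups of 5); hydrogen peroxide, OO (phenol oxygen of 6)
Why: Bromine–lithium exchange on the symmetric dibromide gives the same aryllithium from either bromine and should stop after one exchange; borylation and peroxide oxidation then turn the C–Li bond into C–OH at the same carbon, a standard phenol synthesis.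

Step 4
Reactants: 6 3-(benzyloxy)-5-bromo-2,4-dimethoxyphenol
Product: 7 3-(benzyloxy)-1-bromo-2,4,5-trimethoxybenzene
Conditions: MeI, K2CO3, acetone, reflux
Reagents that add atoms: iodomethane, CI
Why: Williamson methylation of the single phenol completes the ring B oxygen pattern; the remaining bromine marks C1'.

Step 5
Reactants: 7 3-(benzyloxy)-1-bromo-2,4,5-trimethoxybenzene; 8 diethyl malonate
Product: 9 diethyl 2-[3-(benzyloxy)-2,4,5-trimethoxyphenyl]malonate
Conditions: Pd(dba)2 (2 mol %), P(t-Bu)3·HBF4 (4 mol %), K3PO4, toluene, 80 °C
Reagents that add atoms: none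
Why: Palladium-catalysed α-arylation of a malonate; the bulky electron-rich phosphine lets zerovalent palladium insert into the electron-rich, ortho-substituted C–Br bond, and the product is held as its enolate, which prevents a second arylation.

Step 6
Reactants: 9 diethyl 2-[3-(benzyloxy)-2,4,5-trimethoxyphenyl]malonate
Product: 10 2-[3-(benzyloxy)-2,4,5-trimethoxyphenyl]propane-1,3-diol
Conditions: LiAlH4, THF, 0 °C to rt (9 added slowly to the hydride)
Reagents that add atoms: none
Why: Hydride reduction of both esters to the prochiral 1,3-diol; inverse addition at low temperature keeps enolization of the malonate, which would stall the reduction, to a minimum.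

Step 7
Reactants: 10 2-[3-(benzyloxy)-2,4,5-trimethoxyphenyl]propane-1,3-diol
Product: 11 (2S)-2-[3-(benzyloxy)-2,4,5-trimethoxyphenyl]-3-hydroxypropyl acetate
Conditions: lipase from Burkholderia cepacia (Amano PS, immobilized), vinyl acetate, t-BuOMe, rt
Reagents that add atoms: vinyl acetate, C=COC(C)=O
Why: Enzymatic desymmetrization of a 2-aryl-1,3-diol by irreversible transesterification; the chiral active site of the lipase distinguishes the two enantiotopic hydroxymethyl groups and so sets the C3 stereocentre, and further acetylation of the minor monoacetate to the diacetate should raise the enantiomeric purity of 11.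

Step 8
Reactants: 11 (2S)-2-[3-(benzyloxy)-2,4,5-trimethoxyphenyl]-3-hydroxypropyl acetate
Product: 12 (2R)-2-[3-(benzyloxy)-2,4,5-trimethoxyphenyl]-3-[(triisopropylsilyl)oxy]propyl acetate
Conditions: TIPSOTf, 2,6-lutidine, CH2Cl2, −78 °C
Reagents that add atoms: triisopropylsilyl trifluoromethanesulfonate, CC(C)[Si](OS(=O)(=O)C(F)(F)F)(C(C)C)C(C)C
Why: Silylation with a silyl triflate at −78 °C should outrun acyl migration between the two oxygens, which would racemize 11; no bond to the stereocentre is changed, and the descriptor switches from S to R only because the priorities change.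

Step 9
Reactants: 12 (2R)-2-[3-(benzyloxy)-2,4,5-trimethoxyphenyl]-3-[(triisopropylsilyl)oxy]propyl acetate
Product: 13 (2R)-2-[3-(benzyloxy)-2,4,5-trimethoxyphenyl]-3-[(triisopropylsilyl)oxy]propan-1-ol
Conditions: K2CO3 (0.2 equiv), MeOH, 0 °C
Reagents that add atoms: none
Why: Base-catalysed transesterification of a primary acetate; the bulky triisopropylsilyl group should neither be cleaved nor migrate to the free hydroxyl under catalytic carbonate at 0 °C, so the configuration is kept.

Step 10
Reactants: 13 (2R)-2-[3-(benzyloxy)-2,4,5-trimethoxyphenyl]-3-[(triisopropylsilyl)oxy]propan-1-ol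
Product: 14 {[(2S)-2-[3-(benzyloxy)-2,4,5-trimethoxyphenyl]-3-iodopropyl]oxy}triisopropylsilane
Conditions: I2, PPh3, imidazole, CH2Cl2, 0 °C to rt
Reagents that add atoms: iodine, II
Why: Appel-type iodination of a primary alcohol by SN2 displacement of the oxyphosphonium group; the reaction is at the CH2 carbon that becomes C4 and leaves the stereocentre untouched.

Step 11
Reactants: 14 {[(2S)-2-[3-(benzyloxy)-2,4,5-trimethoxyphenyl]-3-iodopropyl]oxy}triisopropylsilane; 15 methyl 4-methoxy-3-oxobutanoate (methyl 4-methoxyacetoacetate)
Product: 16 methyl (4S)-4-[3-(benzyloxy)-2,4,5-trimethoxyphenyl]-2-(methoxyacetyl)-5-[(triisopropylsilyl)oxy]pentanoate (mixture of C2 epimers)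
Conditions: 15 (1.5 equiv), NaH, DMF, 0 °C; then 14, 60 °C
Reagents that add atoms: none
Why: Acetoacetic ester alkylation; the soft, weakly basic enolate of 15 reacts at the carbon between the two carbonyl groups with the primary iodide by SN2, which should keep E2 elimination towards the 2-arylpropene low. The new centre is not controlled and is lost later.

Step 12
Reactants: 16 methyl (4S)-4-[3-(benzyloxy)-2,4,5-trimethoxyphenyl]-2-(methoxyacetyl)-5-[(triisopropylsilyl)oxy]pentanoate; 17 methyl acrylate
Product: 18 dimethyl 2-{(2S)-2-[3-(benzyloxy)-2,4,5-trimethoxyphenyl]-3-[(triisopropylsilyl)oxy]propyl}-2-(methoxyacetyl)pentanedioate (mixture of epimers at the quaternary carbon)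
Conditions: 17 (1.5 equiv), DBU (0.2 equiv), MeCN, rt
Reagents that add atoms: none
Why: Base-catalysed Michael addition of an α-substituted β-keto ester brings in C5, C6 and C7 and forms the quaternary carbon; a catalytic amidine base is used because alkoxide could cleave the β-keto ester by retro-Claisen reaction.

Step 13
Reactants: 18 dimethyl 2-{(2S)-2-[3-(benzyloxy)-2,4,5-trimethoxyphenyl]-3-[(triisopropylsilyl)oxy]propyl}-2-(methoxyacetyl)pentanedioate
Product: 19 methyl (6S)-6-[3-(benzyloxy)-2,4,5-trimethoxyphenyl]-4-(methoxyacetyl)-7-[(triisopropylsilyl)oxy]heptanoate (mixture of C4 epimers)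
Conditions: LiCl, H2O (2 equiv), DMSO, 140 °C
Reagents that add atoms: none
Why: Krapcho dealkoxycarbonylation; chloride demethylates the ester that is geminal to the ketone, since only that carboxylate loses CO2, and the remote ester at C7 is kept. The triisopropylsilyl ether is chosen to withstand chloride at this temperature.

Step 14
Reactants: 19 methyl (6S)-6-[3-(benzyloxy)-2,4,5-trimethoxyphenyl]-4-(methoxyacetyl)-7-[(triisopropylsilyl)oxy]heptanoate
Product: 20 4-{(2S)-2-[3-(benzyloxy)-2,4,5-trimethoxyphenyl]-3-[(triisopropylsilyl)oxy]propyl}-2-methoxycyclohexane-1,3-dione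
Conditions: NaOMe (2.5 equiv), MeOH–toluene, 80 °C; then aq. HCl, 0 °C, to pH 3
Reagents that add atoms: none
Why: Methoxide reversibly deprotonates the methoxymethyl carbon C8 of the ketone; this enolate adds to the ester carbonyl C7 and loss of methoxide closes ring A, forming the C7–C8 bond. The closest known reaction type is the Dieckmann-type Claisen cyclization of 5-oxoalkanoates to cyclohexane-1,3-diones. The ring closes in the 6-(enolendo)-exo-trig mode, which is favoured. No stereocentre is created: C4a is epimeric and becomes aromatic later, C8 is part of the enolized dione, and C3 has no acidic hydrogen and no carbonyl neighbour, so its configuration is carried through. The step needs regioselective use of one enolate, and the substrate secures it through ring size: the other two enolizable carbons, C4a and C6, could only form four-membered rings. The dione is a vinylogous acid and is removed from the equilibrium as its enolate, which should pull the reversible condensation to completion and protect the product from retro-Claisen cleavage. Dilution is used to disfavour intermolecular ester condensation.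

Step 15
Reactants: 20 4-{(2S)-2-[3-(benzyloxy)-2,4,5-trimethoxyphenyl]-3-[(triisopropylsilyl)oxy]propyl}-2-methoxycyclohexane-1,3-dione
Product: 21 4-{(2S)-2-[3-(benzyloxy)-2,4,5-trimethoxyphenyl]-3-[(triisopropylsilyl)oxy]propyl}-2-methoxybenzene-1,3-diol
Conditions: Pd(OCOCF3)2 (5 mol %), 2-(dimethylamino)pyridine (10 mol %), TsOH·H2O (20 mol %), DMSO, O2 (1 atm), 80 °C
Reagents that add atoms: none
Why: Palladium-catalysed aerobic dehydrogenation of a cyclic ketone to a phenol; divalent palladium should form a carbon-bound enolate at C6 or C4a, β-hydride elimination from C5 gives the cyclohexenedione, which tautomerizes to the resorcinol, and O2 reoxidizes the catalyst. Only one dehydrogenation is needed, and partial loss of the silyl ether would be harmless because it is removed in the next step.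

Step 16
Reactants: 21 4-{(2S)-2-[3-(benzyloxy)-2,4,5-trimethoxyphenyl]-3-[(triisopropylsilyl)oxy]propyl}-2-methoxybenzene-1,3-diol
Product: 22 4-{(2S)-2-[3-(benzyloxy)-2,4,5-trimethoxyphenyl]-3-hydroxypropyl}-2-methoxybenzene-1,3-diol
Conditions: Bu4NF, AcOH, THF, 0 °C to rt
Reagents that add atoms: none
Why: Fluoride cleavage of the silyl ether; acetic acid keeps the resorcinol protonated and so limits air oxidation of the electron-rich ring.

Step 17
Reactants: 22 4-{(2S)-2-[3-(benzyloxy)-2,4,5-trimethoxyphenyl]-3-hydroxypropyl}-2-methoxybenzene-1,3-diol
Product: 23 (3S)-3-[3-(benzyloxy)-2,4,5-trimethoxyphenyl]-8-methoxychroman-7-ol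
Conditions: PPh3, DIAD, THF (0.01 M), 0 °C to rt
Reagents that add atoms: none
Why: Intramolecular Mitsunobu etherification (6-exo-tet); only the C8a hydroxyl can reach the activated primary carbon C2 through a six-membered ring, the C7 hydroxyl cannot, and high dilution suppresses intermolecular etherification. The displacement is at CH2, so C3 keeps its configuration.

Step 18
Reactants: 23 (3S)-3-[3-(benzyloxy)-2,4,5-trimethoxyphenyl]-8-methoxychroman-7-ol
Product: 24 (3S)-3-(3-hydroxy-2,4,5-trimethoxyphenyl)-8-methoxychroman-7-ol
Conditions: H2 (1 atm), 10% Pd/C, EtOAc–MeOH, rt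
Reagents that add atoms: none
Why: Hydrogenolysis of the benzyl aryl ether; O1–C2 is an alkyl aryl ether and C4 carries no heteroatom, so no other bond should be cleaved and C3 is not affected.

## Compound list

1 | 2,6-dimethoxyphenol | COc1cccc(OC)c1O | starting material
2 | 2-(benzyloxy)-1,3-dimethoxybenzene | COc1cccc(OC)c1OCc1ccccc1 | intermediate
3 | 3-(benzyloxy)-1,5-dibromo-2,4-dimethoxybenzene | COc1c(Br)cc(Br)c(OC)c1OCc1ccccc1 | intermediate
4 | [3-(benzyloxy)-5-bromo-2,4-dimethoxyphenyl]lithium | [Li]c1cc(Br)c(OC)c(OCc2ccccc2)c1OC | intermediate (not isolated)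
5 | dimethyl [3-(benzyloxy)-5-bromo-2,4-dimethoxyphenyl]boronate | COB(OC)c1cc(Br)c(OC)c(OCc2ccccc2)c1OC | intermediate (not isolated)
6 | 3-(benzyloxy)-5-bromo-2,4-dimethoxyphenol | Oc1cc(Br)c(OC)c(OCc2ccccc2)c1OC | intermediate
7 | 3-(benzyloxy)-1-bromo-2,4,5-trimethoxybenzene | COc1cc(Br)c(OC)c(OCc2ccccc2)c1OC | intermediate
8 | diethyl malonate | CCOC(=O)CC(=O)OCC | starting material
9 | diethyl 2-[3-(benzyloxy)-2,4,5-trimethoxyphenyl]malonate | CCOC(=O)C(C(=O)OCC)c1cc(OC)c(OC)c(OCc2ccccc2)c1OC | intermediate
10 | 2-[3-(benzyloxy)-2,4,5-trimethoxyphenyl]propane-1,3-diol | OCC(CO)c1cc(OC)c(OC)c(OCc2ccccc2)c1OC | intermediate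
11 | (2S)-2-[3-(benzyloxy)-2,4,5-trimethoxyphenyl]-3-hydroxypropyl acetate | CC(=O)OC[C@H](CO)c1cc(OC)c(OC)c(OCc2ccccc2)c1OC | intermediate
12 | (2R)-2-[3-(benzyloxy)-2,4,5-trimethoxyphenyl]-3-[(triisopropylsilyl)oxy]propyl acetate | CC(=O)OC[C@H](CO[Si](C(C)C)(C(C)C)C(C)C)c1cc(OC)c(OC)c(OCc2ccccc2)c1OC | intermediate
13 | (2R)-2-[3-(benzyloxy)-2,4,5-trimethoxyphenyl]-3-[(triisopropylsilyl)oxy]propan-1-ol | OC[C@H](CO[Si](C(C)C)(C(C)C)C(C)C)c1cc(OC)c(OC)c(OCc2ccccc2)c1OC | intermediate
14 | {[(2S)-2-[3-(benzyloxy)-2,4,5-trimethoxyphenyl]-3-iodopropyl]oxy}triisopropylsilane | IC[C@H](CO[Si](C(C)C)(C(C)C)C(C)C)c1cc(OC)c(OC)c(OCc2ccccc2)c1OC | intermediate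
15 | methyl 4-methoxy-3-oxobutanoate (methyl 4-methoxyacetoacetate) | COCC(=O)CC(=O)OC | starting material
16 | methyl (4S)-4-[3-(benzyloxy)-2,4,5-trimethoxyphenyl]-2-(methoxyacetyl)-5-[(triisopropylsilyl)oxy]pentanoate | COCC(=O)C(C(=O)OC)C[C@H](CO[Si](C(C)C)(C(C)C)C(C)C)c1cc(OC)c(OC)c(OCc2ccccc2)c1OC | intermediate
17 | methyl acrylate | C=CC(=O)OC | starting material
18 | dimethyl 2-{(2S)-2-[3-(benzyloxy)-2,4,5-trimethoxyphenyl]-3-[(triisopropylsilyl)oxy]propyl}-2-(methoxyacetyl)pentanedioate | COCC(=O)C(CCC(=O)OC)(C(=O)OC)C[C@H](CO[Si](C(C)C)(C(C)C)C(C)C)c1cc(OC)c(OC)c(OCc2ccccc2)c1OC | intermediate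
19 | methyl (6S)-6-[3-(benzyloxy)-2,4,5-trimethoxyphenyl]-4-(methoxyacetyl)-7-[(triisopropylsilyl)oxy]heptanoate | COCC(=O)C(CCC(=O)OC)C[C@H](CO[Si](C(C)C)(C(C)C)C(C)C)c1cc(OC)c(OC)c(OCc2ccccc2)c1OC | intermediate
20 | 4-{(2S)-2-[3-(benzyloxy)-2,4,5-trimethoxyphenyl]-3-[(triisopropylsilyl)oxy]propyl}-2-methoxycyclohexane-1,3-dione | COC1C(=O)CCC(C[C@H](CO[Si](C(C)C)(C(C)C)C(C)C)c2cc(OC)c(OC)c(OCc3ccccc3)c2OC)C1=O | intermediate
21 | 4-{(2S)-2-[3-(benzyloxy)-2,4,5-trimethoxyphenyl]-3-[(triisopropylsilyl)oxy]propyl}-2-methoxybenzene-1,3-diol | COc1c(O)ccc(C[C@H](CO[Si](C(C)C)(C(C)C)C(C)C)c2cc(OC)c(OC)c(OCc3ccccc3)c2OC)c1O | intermediate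
22 | 4-{(2S)-2-[3-(benzyloxy)-2,4,5-trimethoxyphenyl]-3-hydroxypropyl}-2-methoxybenzene-1,3-diol | COc1c(O)ccc(C[C@H](CO)c2cc(OC)c(OC)c(OCc3ccccc3)c2OC)c1O | intermediate
23 | (3S)-3-[3-(benzyloxy)-2,4,5-trimethoxyphenyl]-8-methoxychroman-7-ol | COc1cc([C@H]2COc3c(ccc(O)c3OC)C2)c(OC)c(OCc2ccccc2)c1OC | intermediate
24 | (3S)-3-(3-hydroxy-2,4,5-trimethoxyphenyl)-8-methoxychroman-7-ol | COc1cc([C@H]2COc3c(ccc(O)c3OC)C2)c(OC)c(O)c1OC | target

## Step count and least certain steps

Total: 18 steps. Longest linear sequence: 18 steps from 1; compounds 8, 15 and 17 are bought and enter in steps 5, 11 and 12.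

Step 14 (key step). The enolate at C8 is the only productive one, but it is destabilized by the adjacent methoxy oxygen, so ring closure may be slow. Deprotonation at C4a followed by retro-Michael loss of the acrylate unit, or intermolecular ester condensation, could then consume the substrate. Fallback, from iodide 14 back to dione 20: ring A is taken as a preformed dione and the C4–C4a bond is made last. Commercial 2-methoxybenzene-1,3-diol F1 would be partially hydrogenated (H2, Raney Ni, aqueous NaOH) to 2-methoxycyclohexane-1,3-dione F2. This would be converted with EtOH and TsOH under azeotropic water removal into 3-ethoxy-2-methoxycyclohex-2-en-1-one F3. Its kinetic lithium enolate (LiN(iPr)2, THF–DMPU, −78 °C) would be alkylated at C6 with 14 to give the 6-alkyl-3-ethoxy-2-methoxycyclohex-2-en-1-one F4. Hydrolysis of the enol ether with dilute aqueous HCl in THF would return to 20.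

Step 15. The acidic dione may bind the catalyst as an oxygen-bound palladium enolate, which makes carbon-palladation at C6 or C4a slow, and the electron-rich resorcinol formed may be oxidized further under O2. Fallback, from 20 back to 23: the pyran ring is closed before aromatization and the dehydrogenation is done by selenium chemistry. Desilylation of 20 with Bu4NF would give the hydroxy dione 4-{(2S)-2-[3-(benzyloxy)-2,4,5-trimethoxyphenyl]-3-hydroxypropyl}-2-methoxycyclohexane-1,3-dione F5. TsOH in toluene with removal of water would condense the hydroxyl with the only carbonyl it can reach, C8a, to give the bicyclic enol ether (3S)-3-[3-(benzyloxy)-2,4,5-trimethoxyphenyl]-8-methoxy-2,3,4,4a,5,6-hexahydro-7H-chromen-7-one F6. Its lithium enolate (LiN(iPr)2, THF, −78 °C) with PhSeCl would give the 6-phenylselanyl ketone F7. Oxidation with H2O2 and selenoxide elimination would introduce the C5=C6 double bond, and the dienone would tautomerize to phenol 23. This fallback also replaces steps 16 and 17.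

Step 7. Poor discrimination between the two hydroxymethyl groups, caused by the ortho methoxy group of the aryl ring, or acetylation of the opposite arm, would give 11 with low or inverted enantiomeric purity. Acyl migration in 11 would erode it further. Fallback, from 10 back to 11: the diol would be acetylated completely (Ac2O, pyridine) to 2-[3-(benzyloxy)-2,4,5-trimethoxyphenyl]propane-1,3-diyl diacetate F8. A lipase would then hydrolyse one ester in phosphate buffer at pH 7. An enzyme that acts on the same enantiotopic arm in both directions gives, by hydrolysis, the mirror image of the monoacetate that it gives by acetylation, so the sense is inverted and the selectivity is set on a different substrate.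

Step 13. At 140 °C chloride may remove the silyl group, and water may cleave the methoxyacetyl group from the quaternary carbon by retro-Claisen reaction before decarboxylation is complete. Fallback, from 14 and 15 back to 19: the ester to be removed is made an allyl ester so that it leaves at room temperature. Transesterification of 15 with allyl alcohol (DMAP cat., toluene, reflux) would give prop-2-en-1-yl 4-methoxy-3-oxobutanoate F9. Alkylation with 14 as in step 11 would give prop-2-en-1-yl (4S)-4-[3-(benzyloxy)-2,4,5-trimethoxyphenyl]-2-(methoxyacetyl)-5-[(triisopropylsilyl)oxy]pentanoate F10. Michael addition to 17 as in step 12 would give the mixed allyl methyl diester F11. Pd(PPh3)4 and morpholine in THF at rt would remove the allyl group, and the β-keto acid would lose CO2 to give 19.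

## Further compounds

F1 | step 14 | 2-methoxybenzene-1,3-diol (commercial) | COc1c(O)cccc1O
F2 | step 14 | 2-methoxycyclohexane-1,3-dione | COC1C(=O)CCCC1=O
F3 | step 14 | 3-ethoxy-2-methoxycyclohex-2-en-1-one | CCOC1=C(OC)C(=O)CCC1
F4 | step 14 | 6-{(2S)-2-[3-(benzyloxy)-2,4,5-trimethoxyphenyl]-3-[(triisopropylsilyl)oxy]propyl}-3-ethoxy-2-methoxycyclohex-2-en-1-one | CCOC1=C(OC)C(=O)C(C[C@H](CO[Si](C(C)C)(C(C)C)C(C)C)c2cc(OC)c(OC)c(OCc3ccccc3)c2OC)CC1
F5 | step 15 | 4-{(2S)-2-[3-(benzyloxy)-2,4,5-trimethoxyphenyl]-3-hydroxypropyl}-2-methoxycyclohexane-1,3-dione | COC1C(=O)CCC(C[C@H](CO)c2cc(OC)c(OC)c(OCc3ccccc3)c2OC)C1=O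
F6 | step 15 | (3S)-3-[3-(benzyloxy)-2,4,5-trimethoxyphenyl]-8-methoxy-2,3,4,4a,5,6-hexahydro-7H-chromen-7-one | COc1cc([C@H]2COC3=C(OC)C(=O)CCC3C2)c(OC)c(OCc2ccccc2)c1OC
F7 | step 15 | (3S)-3-[3-(benzyloxy)-2,4,5-trimethoxyphenyl]-8-methoxy-6-(phenylselanyl)-2,3,4,4a,5,6-hexahydro-7H-chromen-7-one | COc1cc([C@H]2COC3=C(OC)C(=O)C([Se]c4ccccc4)CC3C2)c(OC)c(OCc2ccccc2)c1OC
F8 | step 7 | 2-[3-(benzyloxy)-2,4,5-trimethoxyphenyl]propane-1,3-diyl diacetate | CC(=O)OCC(COC(C)=O)c1cc(OC)c(OC)c(OCc2ccccc2)c1OC
F9 | step 13 | prop-2-en-1-yl 4-methoxy-3-oxobutanoate | COCC(=O)CC(=O)OCC=C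
F10 | step 13 | prop-2-en-1-yl (4S)-4-[3-(benzyloxy)-2,4,5-trimethoxyphenyl]-2-(methoxyacetyl)-5-[(triisopropylsilyl)oxy]pentanoate | COCC(=O)C(C(=O)OCC=C)C[C@H](CO[Si](C(C)C)(C(C)C)C(C)C)c1cc(OC)c(OC)c(OCc2ccccc2)c1OC
F11 | step 13 | 5-methyl 1-(prop-2-en-1-yl) 2-{(2S)-2-[3-(benzyloxy)-2,4,5-trimethoxyphenyl]-3-[(triisopropylsilyl)oxy]propyl}-2-(methoxyacetyl)pentanedioate | COCC(=O)C(CCC(=O)OC)(C(=O)OCC=C)C[C@H](CO[Si](C(C)C)(C(C)C)C(C)C)c1cc(OC)c(OC)c(OCc2ccccc2)c1OC
A1 | alternative 1 | cis-8-hydroxy-3-isopropoxy-4,9-dimethoxypterocarpan | COc1cc2c(cc1O)[C@H]1COc3c(ccc(OC(C)C)c3OC)[C@H]1O2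
A2 | alternative 1 | 2-methoxy-1,4-benzoquinone | COC1=CC(=O)C=CC1=O
A3 | alternative 1 | 7-isopropoxy-8-methoxy-2H-chromene | COc1c(OC(C)C)ccc2C=CCOc12
A4 | alternative 2 | (3S)-7-(methoxymethoxy)-3-[2,4,5-trimethoxy-3-(methoxymethoxy)phenyl]chroman-8-ol | COc1cc([C@H]2COc3c(ccc(OCOC)c3O)C2)c(OC)c(OCOC)c1OC
A5 | alternative 2 | (2S)-3-[2-bromo-4-(methoxymethoxy)phenyl]-2-[2,4,5-trimethoxy-3-(methoxymethoxy)phenyl]propan-1-ol | COCOc1ccc(C[C@H](CO)c2cc(OC)c(OC)c(OCOC)c2OC)c(Br)c1
A6 | alternative 3 | (3S)-2,3-cis-7-(benzyloxy)-3-[3-(benzyloxy)-2,4,5-trimethoxyphenyl]-8-methoxy-2-[(1R,2S)-2-phenylcyclohexyloxy]chroman | COc1cc([C@H]2[C@@H](O[C@@H]4CCCC[C@H]4c4ccccc4)Oc3c(ccc(OCc4ccccc4)c3OC)C2)c(OC)c(OCc2ccccc2)c1OC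
A7 | alternative 3 | tert-butyl 3-(benzyloxy)-6-(hydroxymethyl)-2-methoxyphenyl carbonate | COc1c(OCc2ccccc2)ccc(CO)c1OC(=O)OC(C)(C)C
A8 | alternative 3 | 3-(benzyloxy)-1,2,5-trimethoxy-4-{(Z)-2-[(1R,2S)-2-phenylcyclohexyloxy]ethenyl}benzene | COc1cc(/C=C\O[C@@H]2CCCC[C@H]2c2ccccc2)c(OC)c(OCc2ccccc2)c1OC
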